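**Retrosynthetic overview**
- The last operations are neutral. Hydrogenolysis removes two benzyl ethers and one benzyl ester, and before that one dioxolane is hydrolysed.
- The depside (aryl ester) C–O bond is cut into an A-ring acid (ketone masked as a dioxolane) and a B-ring benzyl 2,4-dihydroxybenzoate that is acylated at its 4-OH.
- Both halves come from one keto ester, methyl 2,4-bis(benzyloxy)-6-(2-oxoheptyl)benzoate.
- The key C–C bond is ArCH2–C(=O)C5H11. It is made by a crossed Claisen-type acylation of the lateral (vinylogous) ester enolate of dibenzylated methyl orsellinate with the Weinreb amide of hexanoic acid.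
- No carbocycle is built, because both benzene rings are bought as methyl orsellinate. The only ring made is the temporary dioxolane, closed in step 4 and opened in step 10.

**Assumption:** the SMILES holds no stereocentre and no stereogenic double bond, so the target (4-O-demethylmicrophyllinic acid) is achiral and no stereocontrol is needed.

**Step 1**
Reactants: 1 methyl orsellinate (methyl 2,4-dihydroxy-6-methylbenzoate)
Product: 2 methyl 2,4-bis(benzyloxy)-6-methylbenzoate
Conditions: BnBr (2.6 equiv), K2CO3 (3 equiv), DMF, 70 °C, 16 h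
Reagents that add atoms: benzyl bromide, BrCc1ccccc1
Why: Williamson ether synthesis, where warm DMF with excess base also alkylates the hydrogen-bonded 2-OH, and benzyl is chosen because it leaves under neutral hydrogenolysis at the end.

**Step 2**
Reactants: 3 hexanoyl chloride
Product: 4 N-methoxy-N-methylhexanamide
Conditions: MeNH(OMe)·HCl (1.1 equiv), K2CO3 (2.5 equiv), CH2Cl2/H2O, 0 °C to rt
Reagents that add atoms: N,O-dimethylhydroxylamine hydrochloride, CNOC.Cl
Why: Schotten–Baumann acylation of the amine is fast and clean and gives an acyl donor that cannot over-add.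

**Step 3**
Reactants: 2 methyl 2,4-bis(benzyloxy)-6-methylbenzoate; 4 N-methoxy-N-methylhexanamide
Product: 7 methyl 2,4-bis(benzyloxy)-6-(2-oxoheptyl)benzoate, via lithiated toluate 5 (not isolated), via lithium hemiaminal adduct 6 (not isolated)
Conditions: 2 added to LDA (commercial solution, 1.3 equiv), THF, −78 °C, 30 min; then 4 (1.5 equiv), −78 °C, 2 h; AcOH (in THF) quench at −78 °C
Reagents that add atoms: none
Why: This is a crossed Claisen-type condensation in which the ortho-toluate anion (a vinylogous ester enolate) is C-acylated by the Weinreb amide; the chelated adduct 6 releases the ketone only on the cold acid quench, so neither over-addition nor enolate lactonisation occurs.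

**Step 4**
Reactants: 7 methyl 2,4-bis(benzyloxy)-6-(2-oxoheptyl)benzoate
Product: 8 methyl 2,4-bis(benzyloxy)-6-[(2-pentyl-1,3-dioxolan-2-yl)methyl]benzoate
Conditions: TMSOCH2CH2OTMS (2 equiv), TMSOTf (0.05 equiv), CH2Cl2, −78 to −20 °C; pyridine quench
Reagents that add atoms: 1,2-bis(trimethylsilyloxy)ethane, C[Si](C)(C)OCCO[Si](C)(C)C
Why: Noyori ketalisation works at low temperature without hot acid, so the keto ester does not close to an isocoumarin and the benzyl ethers and ester are untouched.

**Step 5**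
Reactants: 8 methyl 2,4-bis(benzyloxy)-6-[(2-pentyl-1,3-dioxolan-2-yl)methyl]benzoate
Product: 10 2,4-bis(benzyloxy)-6-[(2-pentyl-1,3-dioxolan-2-yl)methyl]benzoic acid, via potassium carboxylate 9 (not isolated)
Conditions: KOH (10 equiv), DMSO/H2O 4:1, 100 °C, 16 h; then 0 °C, 1 M HCl to pH 4, immediate extraction (EtOAc); used promptly
Reagents that add atoms: potassium hydroxide, [K+].[OH-]
Why: Saponification of the di-ortho-substituted ester needs poorly solvated hydroxide in DMSO, conditions under which the ketal and benzyl ethers are inert, and the brief cold acidification spares the ketal.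

**Step 6**
Reactants: 7 methyl 2,4-bis(benzyloxy)-6-(2-oxoheptyl)benzoate
Product: 12 2,4-bis(benzyloxy)-6-(2-oxoheptyl)benzoic acid, via potassium keto carboxylate 11 (not isolated)
Conditions: KOH (5 equiv), EtOH/H2O 4:1, reflux, 8 h; then 0 °C, 1 M HCl to pH 3, extraction
Reagents that add atoms: potassium hydroxide, [K+].[OH-]
Why: Saponification in aqueous base ends at the ring-open keto carboxylate, which can no longer undergo intramolecular acylation, and cold acidification gives the keto acid.

**Step 7**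
Reactants: 12 2,4-bis(benzyloxy)-6-(2-oxoheptyl)benzoic acid
Product: 13 olivetonic acid (2,4-dihydroxy-6-(2-oxoheptyl)benzoic acid)
Conditions: H2 (1 atm), 10% Pd/C, EtOAc, rt, 3 h; filtered, concentrated below 30 °C, used directly
Reagents that add atoms: none
Why: Catalytic hydrogenolysis removes aryl benzyl ethers under neutral conditions that leave the unconjugated ketone alone and avoid decarboxylation or lactonisation.

**Step 8**
Reactants: 13 olivetonic acid
Product: 14 benzyl 2,4-dihydroxy-6-(2-oxoheptyl)benzoate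
Conditions: BnBr (1.05 equiv), KHCO3 (1.2 equiv), DMF, rt to 40 °C, 12 h
Reagents that add atoms: benzyl bromide, BrCc1ccccc1
Why: In this SN2 O-alkylation bicarbonate deprotonates only the carboxylic acid, so the phenols stay free, and steric hindrance at the acyl carbon does not matter.

**Step 9**
Reactants: 10 2,4-bis(benzyloxy)-6-[(2-pentyl-1,3-dioxolan-2-yl)methyl]benzoic acid; 14 benzyl 2,4-dihydroxy-6-(2-oxoheptyl)benzoate
Product: 15 benzyl 4-({2,4-bis(benzyloxy)-6-[(2-pentyl-1,3-dioxolan-2-yl)methyl]benzoyl}oxy)-2-hydroxy-6-(2-oxoheptyl)benzoate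
Conditions: DCC (1.2 equiv), DMAP (0.15 equiv), CH2Cl2, 0 °C to rt, 16 h
Reagents that add atoms: none
Why: In this Steglich esterification the 2-OH of 14 is held in a hydrogen bond to the ester carbonyl and is hindered, so only the 4-OH is acylated, and the ketal stops the activated acid from closing to an isocoumarin.

**Step 10**
Reactants: 15 ketal-protected tribenzyl depside
Product: 16 benzyl 4-{[2,4-bis(benzyloxy)-6-(2-oxoheptyl)benzoyl]oxy}-2-hydroxy-6-(2-oxoheptyl)benzoate
Conditions: 1 M aq HCl/THF 1:4, rt, 3–6 h (TLC control); NaHCO3 quench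
Reagents that add atoms: water, O
Why: Mild acid-catalysed ketal hydrolysis at room temperature is far faster than any attack on the aryl ester, benzyl ester or benzyl ethers.

**Step 11**
Reactants: 16 tribenzyl diketo depside
Product: 17 4-{[2,4-dihydroxy-6-(2-oxoheptyl)benzoyl]oxy}-2-hydroxy-6-(2-oxoheptyl)benzoic acid (target)
Conditions: H2 (1 atm), 10% Pd/C, EtOAc, rt, 3 h; Celite filtration, crystallisation
Reagents that add atoms: none
Why: Global catalytic hydrogenolysis of two benzyl ethers and the benzyl ester is neutral, so the base-labile depside link, the two ketones and the lactonisation-prone keto acid survive; no stereocentre has to be set.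

**Compound list**
1 | methyl orsellinate (methyl 2,4-dihydroxy-6-methylbenzoate) | COC(=O)c1c(C)cc(O)cc1O | starting material
2 | methyl 2,4-bis(benzyloxy)-6-methylbenzoate | COC(=O)c1c(C)cc(OCc2ccccc2)cc1OCc1ccccc1 | intermediate
3 | hexanoyl chloride | CCCCCC(=O)Cl | starting material
4 | N-methoxy-N-methylhexanamide | CCCCCC(=O)N(C)OC | intermediate
5 | lithiated toluate, methyl 2,4-bis(benzyloxy)-6-(lithiomethyl)benzoate (formed in the flask) | [Li]Cc1cc(OCc2ccccc2)cc(OCc2ccccc2)c1C(=O)OC | intermediate
6 | lithium hemiaminal adduct of 5 to 4 (formed in the flask, transient racemic centre) | CCCCCC(O[Li])(Cc1cc(OCc2ccccc2)cc(OCc2ccccc2)c1C(=O)OC)N(C)OC | intermediate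
7 | methyl 2,4-bis(benzyloxy)-6-(2-oxoheptyl)benzoate | CCCCCC(=O)Cc1cc(OCc2ccccc2)cc(OCc2ccccc2)c1C(=O)OC | intermediate
8 | methyl 2,4-bis(benzyloxy)-6-[(2-pentyl-1,3-dioxolan-2-yl)methyl]benzoate | CCCCCC1(Cc2cc(OCc3ccccc3)cc(OCc3ccccc3)c2C(=O)OC)OCCO1 | intermediate
9 | potassium carboxylate, potassium 2,4-bis(benzyloxy)-6-[(2-pentyl-1,3-dioxolan-2-yl)methyl]benzoate (formed in the flask) | CCCCCC1(Cc2cc(OCc3ccccc3)cc(OCc3ccccc3)c2C(=O)[O-])OCCO1.[K+] | intermediate
10 | 2,4-bis(benzyloxy)-6-[(2-pentyl-1,3-dioxolan-2-yl)methyl]benzoic acid | CCCCCC1(Cc2cc(OCc3ccccc3)cc(OCc3ccccc3)c2C(=O)O)OCCO1 | intermediate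
11 | potassium keto carboxylate, potassium 2,4-bis(benzyloxy)-6-(2-oxoheptyl)benzoate (formed in the flask) | CCCCCC(=O)Cc1cc(OCc2ccccc2)cc(OCc2ccccc2)c1C(=O)[O-].[K+] | intermediate
12 | 2,4-bis(benzyloxy)-6-(2-oxoheptyl)benzoic acid | CCCCCC(=O)Cc1cc(OCc2ccccc2)cc(OCc2ccccc2)c1C(=O)O | intermediate
13 | olivetonic acid (2,4-dihydroxy-6-(2-oxoheptyl)benzoic acid) | CCCCCC(=O)Cc1cc(O)cc(O)c1C(=O)O | intermediate
14 | benzyl 2,4-dihydroxy-6-(2-oxoheptyl)benzoate | CCCCCC(=O)Cc1cc(O)cc(O)c1C(=O)OCc1ccccc1 | intermediate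
15 | benzyl 4-({2,4-bis(benzyloxy)-6-[(2-pentyl-1,3-dioxolan-2-yl)methyl]benzoyl}oxy)-2-hydroxy-6-(2-oxoheptyl)benzoate | CCCCCC(=O)Cc1cc(OC(=O)c2c(OCc3ccccc3)cc(OCc3ccccc3)cc2CC2(CCCCC)OCCO2)cc(O)c1C(=O)OCc1ccccc1 | intermediate
16 | benzyl 4-{[2,4-bis(benzyloxy)-6-(2-oxoheptyl)benzoyl]oxy}-2-hydroxy-6-(2-oxoheptyl)benzoate | CCCCCC(=O)Cc1cc(OC(=O)c2c(OCc3ccccc3)cc(OCc3ccccc3)cc2CC(=O)CCCCC)cc(O)c1C(=O)OCc1ccccc1 | intermediate
17 | 4-{[2,4-dihydroxy-6-(2-oxoheptyl)benzoyl]oxy}-2-hydroxy-6-(2-oxoheptyl)benzoic acid (achiral) | CCCCCC(=O)Cc1cc(OC(=O)c2c(O)cc(O)cc2CC(=O)CCCCC)cc(O)c1C(=O)O | target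

**Total step count:** 11.
**Longest linear sequence:** 8 steps (1, 3, 6, 7, 8, 9, 10, 11, from methyl orsellinate).

**Three steps most likely to fail**

**Step 3 (lateral Claisen-type acylation).**
- Risk: the toluate anion may be quenched by the α-protons of the enolisable amide, or it may attack unreacted 2.
- Fallback: sets out from 2 and comes back at 7.
- Compound 2 is deprotonated with LDA (2.2 equiv, THF, −78 °C). The anion is trapped with the non-enolisable electrophile dimethyl carbonate to give the homophthalate methyl 2,4-bis(benzyloxy)-6-(2-methoxy-2-oxoethyl)benzoate F1.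
- The much more acidic arylacetate CH2 of F1 is converted to its enolate with LiHMDS (2 equiv). This enolate is C-acylated with hexanoyl chloride 3 to give the β-keto diester methyl 2,4-bis(benzyloxy)-6-(1-methoxy-1,3-dioxooctan-2-yl)benzoate F2, which is racemic at a centre that is lost at once.
- Krapcho demethoxycarbonylation (LiCl, wet DMSO, 130 °C) removes the aliphatic ester only and gives 7.

**Step 9 (depside coupling).**
- Risk: the di-ortho-substituted acid may rearrange to the N-acylurea faster than the phenol attacks.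
- Fallback: sets out from 10 and comes back at 15.
- In situ dehydrative coupling is replaced by an isolated, sterically small acyl halide. Compound 10 is treated with cyanuric fluoride and pyridine (CH2Cl2, −10 °C to rt, ketal-safe) to give 2,4-bis(benzyloxy)-6-[(2-pentyl-1,3-dioxolan-2-yl)methyl]benzoyl fluoride F3.
- F3 is added to the preformed 4-phenoxide of 14 (K2CO3, 1 equiv, MeCN, rt) to give 15.

**Step 10 (ketal hydrolysis).**
- Risk: acid may let the freed ketone enol-lactonise onto the aryl ester, which would give an isocoumarin and expel 14.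
- Fallback: sets out from 7 and comes back at 16. It uses a ketone mask that leaves without acid, and it also bypasses step 4.
- Compound 7 with ethane-1,2-dithiol (1.2 equiv) and catalytic I2 in CH2Cl2 gives methyl 2,4-bis(benzyloxy)-6-[(2-pentyl-1,3-dithiolan-2-yl)methyl]benzoate F4.
- KOH in DMSO/H2O at 100 °C followed by acidification gives 2,4-bis(benzyloxy)-6-[(2-pentyl-1,3-dithiolan-2-yl)methyl]benzoic acid F5.
- DCC/DMAP coupling of F5 with 14 gives benzyl 4-({2,4-bis(benzyloxy)-6-[(2-pentyl-1,3-dithiolan-2-yl)methyl]benzoyl}oxy)-2-hydroxy-6-(2-oxoheptyl)benzoate F6.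
- Alkylative hydrolysis (MeI, CaCO3, MeCN/H2O, 45 °C, essentially neutral) gives 16. It is chromatographed free of sulfur before the palladium step.

**Further compounds**
F1 | step 3 | methyl 2,4-bis(benzyloxy)-6-(2-methoxy-2-oxoethyl)benzoate | COC(=O)Cc1cc(OCc2ccccc2)cc(OCc2ccccc2)c1C(=O)OC
F2 | step 3 | methyl 2,4-bis(benzyloxy)-6-(1-methoxy-1,3-dioxooctan-2-yl)benzoate (racemic) | CCCCCC(=O)C(C(=O)OC)c1cc(OCc2ccccc2)cc(OCc2ccccc2)c1C(=O)OC
F3 | step 9 | 2,4-bis(benzyloxy)-6-[(2-pentyl-1,3-dioxolan-2-yl)methyl]benzoyl fluoride | CCCCCC1(Cc2cc(OCc3ccccc3)cc(OCc3ccccc3)c2C(=O)F)OCCO1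
F4 | step 10 | methyl 2,4-bis(benzyloxy)-6-[(2-pentyl-1,3-dithiolan-2-yl)methyl]benzoate | CCCCCC1(Cc2cc(OCc3ccccc3)cc(OCc3ccccc3)c2C(=O)OC)SCCS1
F5 | step 10 | 2,4-bis(benzyloxy)-6-[(2-pentyl-1,3-dithiolan-2-yl)methyl]benzoic acid | CCCCCC1(Cc2cc(OCc3ccccc3)cc(OCc3ccccc3)c2C(=O)O)SCCS1
F6 | step 10 | benzyl 4-({2,4-bis(benzyloxy)-6-[(2-pentyl-1,3-dithiolan-2-yl)methyl]benzoyl}oxy)-2-hydroxy-6-(2-oxoheptyl)benzoate | CCCCCC(=O)Cc1cc(OC(=O)c2c(OCc3ccccc3)cc(OCc3ccccc3)cc2CC2(CCCCC)SCCS2)cc(O)c1C(=O)OCc1ccccc1
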